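Slowness is not this flask's danger: the amber run, with 1 mM of free catalyst, read 88.8% of product at 1.33 min, well before the 6.0 min asked. So the reckoning here is a ledger of what is left once the flask stops changing.

| flask | substrate | partner | free catalyst | remark | time |
|---|---|---|---|---|---|
| amber | 0.010 M | 9 mM | 1 mM | run made earlier |  |
| violet | 0.010 M | 9 mM | 2.2 mM | run made earlier |  |
| grey | 0.010 M | 18 mM | 1.5 mM | run made earlier |  |
| flask | 0.010 M | 9.00 mM | 1.5 mM |  | 6.0 min |

- amber (time / min: product / %, catalyst intermediate B / %): 1.33: 88.8, 5.7; 2.50: 89.8, 8.4; 4.00: 89.7, 8.6; 5.00: 88.7, 8.5; 6.00: 90.5, 9.4; 8.00: 89.1, 9.4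
- violet (time / min: product / %, catalyst intermediate B / %): 0.500: 83.8, 9.2; 1.00: 89.3, 10.5; 1.50: 87.5, 11.4; 2.50: 89.0, 11.0; 4.00: 88.0, 11.0; 8.00: 88.6, 12.3
- grey (time / min: product / %, catalyst intermediate B / %): 0.667: 94.2, 0.4; 2.00: 99.3, 0.4; 3.00: 99.1, 0.3; 5.00: 99.7, 0; 8.00: 99.4, 0.2

(readings scatter by 0.5 percentage points)

- the earlier runs were read with a standard deviation of 0.5 percentage points
- candidate steps: substrate + free catalyst -> catalyst intermediate A; catalyst intermediate A -> catalyst intermediate B; partner + catalyst intermediate B <-> catalyst intermediate C; catalyst intermediate C <-> free catalyst + product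

* product at 6.0 min, in percent of the substrate charged
* catalyst intermediate B at 6.0 min, in percent of the substrate charged

1. Partner is the limiting reagent. Let b be the [partner] left, and take catalyst intermediates A and C as empty. Then [product] = [partner] charged − b. Substrate without partner, d = 1.00 mM, stays on the catalyst, so [catalyst intermediate B] = d + b. The catalyst charge covers this, leaving [free catalyst] = s − b, with s = 0.500 mM in this flask.

2. The books close on the closing ratio, [product][free catalyst] / ([catalyst intermediate B][partner]). In the violet run, catalyst intermediate B averaged 1.14 mM from 1.50 min on. The same entries give 0.143 mM of partner, 1.06 mM of free catalyst and 8.86 mM of product, so the ratio reads 57.5. This is a reading, and it carries the scatter of a small difference.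

3. For this flask, Kr·b·(d + b) = ([partner] charged − b)(s − b) has the root b = 0.0637 mM. My reckoning is therefore 89.4% of product and 10.6% of catalyst intermediate B.

The forecast gives 89.3% of product and 10.4% of catalyst intermediate B, the latter lower than my figure, judging that “the flask is essentially there”.

The flask gives 89.3% of product and 10.7% of catalyst intermediate B.

    substrate + free catalyst → catalyst intermediate A (k = 69.0 /M/s)
    catalyst intermediate A → catalyst intermediate B (k = 1.45 /s)
    partner + catalyst intermediate B ⇌ catalyst intermediate C (K = 72.0 /M, k = 184 /M/s)
    catalyst intermediate C ⇌ free catalyst + product (K = 0.760 M, k = 28.3 /s)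

In the flask, the midpoint of the turnover of substrate with free catalyst came at 0.195 min, and substrate was down to 11.5% at 0.600 min. By 3.00 min substrate stood at 0.0615% and partner at 0.744% of its charge, while catalyst intermediate B held 70.7% of the catalyst charged, and 71.0% at 6.00 min. The ratio 57.5 put the partner left at 0.708% of its charge; the flask holds 0.73%. With 0.0060 M of free catalyst, the same ledger leaves 0.461 mM of partner, 5.12% of its charge; that flask held 5.24% at 6.00 min.

(The earlier runs and the new flask are calculated with made-up constants.)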